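**Retrosynthetic overview**
- The target comes from 4'-hydroxy-5,6,7,8,3',5'-hexamethoxyflavone. The last step is chelation-controlled cleavage of the 5-OMe group that lies peri to C4=O.
- Key disconnection C2–C1': C2 is by nature an acceptor (β-carbon of the vinylogous ester) but is used here as a donor. The C2-zincated chromone is a metalated enol ether, a masked acyl anion ArCOCH2C(=O)(–). It is joined to the C–Br carbon, also an acceptor, of unprotected 4-bromo-2,6-dimethoxyphenol.
- 5,6,7,8-Tetramethoxychromone comes from 2-hydroxy-3,4,5,6-tetramethoxyacetophenone plus one carbon (DMF-DMA).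
- That ketone comes from 3,4,5-trimethoxyphenol by ortho-acetylation, bromination of the last ring C–H and Cu-catalysed Br→OMe exchange. The bromophenol comes from 2,6-dimethoxyphenol.
- Ring order: ring A is bought and filled up, ring C is closed on it, and ring B (bought) is attached last.

Assumption: the target is a planar, achiral flavone without any stereocentre or stereogenic axis, so "single enantiomer" asks for nothing beyond the constitution shown, and no step has to set configuration.

**Step 1**
Reactants: 1 3,4,5-trimethoxyphenol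
Product: 2 1-(6-hydroxy-2,3,4-trimethoxyphenyl)ethan-1-one
Conditions: Ac2O (1.1 equiv), BF3·OEt2 (3 equiv), 70 °C, 2 h; then H2O
Reagents that add atoms: acetic anhydride, CC(=O)OC(C)=O
Why: This is a BF3-promoted Friedel–Crafts ortho-acylation in which the two free ring positions of 1 are equivalent and both lie ortho to OH, and the H-bonded, deactivated ketone 2 does not acylate again; no stereocentre is formed.

**Step 2**
Reactants: 2 1-(6-hydroxy-2,3,4-trimethoxyphenyl)ethan-1-one
Product: 3 1-(3-bromo-2-hydroxy-4,5,6-trimethoxyphenyl)ethan-1-one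
Conditions: NBS (1.05 equiv), dry CH2Cl2, 0 °C → rt, dark, 1 h
Reagents that add atoms: N-bromosuccinimide, O=C1CCC(=O)N1Br
Why: In this electrophilic aromatic bromination the single remaining ring C–H is ortho to OH and to OMe, so it reacts far faster than the acetyl CH3 under non-enolising, non-radical conditions.

**Step 3**
Reactants: 3 1-(3-bromo-2-hydroxy-4,5,6-trimethoxyphenyl)ethan-1-one
Product: 4 1-(2-hydroxy-3,4,5,6-tetramethoxyphenyl)ethan-1-one
Conditions: NaOMe (25 % in MeOH, 8 equiv), CuBr (0.3 equiv), DMF, 110 °C, N2, 6 h; then 2 M HCl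
Reagents that add atoms: sodium methoxide, C[O-].[Na+]
Why: This Ullmann-type methoxylation through a methoxide of monovalent copper is the reaction type that turns 5-bromovanillin into syringaldehyde and hindered bromo-trimethoxytoluenes into tetramethoxytoluenes, and it tolerates a free phenoxide and an aryl methyl ketone.

**Step 4**
Reactants: 4 1-(2-hydroxy-3,4,5,6-tetramethoxyphenyl)ethan-1-one
Product: 6 5,6,7,8-tetramethoxy-4H-chromen-4-one, via enaminone 5 (not isolated)
Conditions: DMF-DMA (3 equiv), toluene, 100 °C, 3 h; evaporate; conc. HCl, CH2Cl2, 40 °C, 1 h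
Reagents that add atoms: N,N-dimethylformamide dimethyl acetal, COC(OC)N(C)C
Why: In this enaminone route to chromones the acetyl CH3 condenses with the amide acetal to the (E)-vinylogous amide 5, and acid lets the ortho-OH add to its β-carbon and expel Me2NH (addition–elimination), which closes ring C and leaves C2–H free.

**Step 5**
Reactants: 7 2,6-dimethoxyphenol
Product: 8 4-bromo-2,6-dimethoxyphenol
Conditions: NBS (1.0 equiv), NaH (1 mol %), CHCl3/MeOH, −45 °C, then reflux 30 min
Reagents that add atoms: N-bromosuccinimide, O=C1CCC(=O)N1Br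
Why: This electrophilic aromatic bromination runs through the phenoxide made by the catalytic base, which steers NBS para to the oxygen and away from the positions activated by the two OMe groups.

**Step 6 (key step)**
Reactants: 6 5,6,7,8-tetramethoxy-4H-chromen-4-one; 8 4-bromo-2,6-dimethoxyphenol
Product: 10 4'-hydroxy-5,6,7,8,3',5'-hexamethoxyflavone, via chromon-2-ylzinc chloride 9 (not isolated)
Conditions: 6 (1.3 equiv), TMPZnCl·LiCl (1.45 equiv, no MgCl2 or other Lewis acid), THF, 25 °C, 1 h; added over 1 h to 8 (1.0 equiv), Pd(OAc)2 (2 mol %), SPhos (4 mol %), THF, 25 → 50 °C, 6 h; sat. aq. NH4Cl (excess 6 recovered)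
Reagents that add atoms: TMPZnCl·LiCl, CC1(C)CCCC(C)(C)N1[Zn]Cl.[Li+].[Cl-] (its Zn and Cl stand only in 9; none of its atoms stay in 10)
Why: C2–H, next to the ring oxygen, is the most acidic C–H of a chromone, so the magnesium-free TMP-zinc base turns this natural acceptor carbon into a metalated enol ether (masked acyl anion and β-acylvinyl anion), which a Negishi cross-coupling on zerovalent palladium joins to the likewise electrophilic C–Br carbon of 8 faster than the weakly basic alkenylzinc is protonated by the free ArOH; no stereocentre is formed.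

**Step 7**
Reactants: 10 4'-hydroxy-5,6,7,8,3',5'-hexamethoxyflavone
Product: 12 5,4'-dihydroxy-6,7,8,3',5'-pentamethoxyflavone, via bis(dichloroboryl) ether 11 (not isolated)
Conditions: BCl3 (1 M in CH2Cl2, 2.5 equiv), CH2Cl2, −78 → 0 °C, 1.5 h; then 1 M aq. HCl, rt
Reagents that add atoms: boron trichloride, ClB(Cl)Cl (its B and Cl stand only in 11; 12 gains only H)
Why: In this chelation-controlled aryl methyl ether cleavage the first BCl3 is taken up by 4'-OH, the second binds C4=O so that only the peri 5-OMe can close a six-membered boron chelate and lose its methyl group to chloride (SN2) at or below 0 °C, and aqueous acid then frees both phenols while the other five OMe groups stay.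

**Compound list**
1 | 3,4,5-trimethoxyphenol | COc1cc(O)cc(OC)c1OC | starting material
2 | 1-(6-hydroxy-2,3,4-trimethoxyphenyl)ethan-1-one | CC(=O)c1c(O)cc(OC)c(OC)c1OC | intermediate
3 | 1-(3-bromo-2-hydroxy-4,5,6-trimethoxyphenyl)ethan-1-one | CC(=O)c1c(O)c(Br)c(OC)c(OC)c1OC | intermediate
4 | 1-(2-hydroxy-3,4,5,6-tetramethoxyphenyl)ethan-1-one | CC(=O)c1c(O)c(OC)c(OC)c(OC)c1OC | intermediate
5 | (E)-3-(dimethylamino)-1-(2-hydroxy-3,4,5,6-tetramethoxyphenyl)prop-2-en-1-one (not isolated) | CN(C)/C=C/C(=O)c1c(O)c(OC)c(OC)c(OC)c1OC | intermediate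
6 | 5,6,7,8-tetramethoxy-4H-chromen-4-one | COc1c(OC)c(OC)c2c(=O)ccoc2c1OC | intermediate
7 | 2,6-dimethoxyphenol (syringol) | COc1cccc(OC)c1O | starting material
8 | 4-bromo-2,6-dimethoxyphenol | COc1cc(Br)cc(OC)c1O | intermediate
9 | (5,6,7,8-tetramethoxy-4-oxo-4H-chromen-2-yl)zinc chloride, LiCl complex (not isolated) | COc1c(OC)c(OC)c2c(=O)cc([Zn]Cl)oc2c1OC | intermediate
10 | 4'-hydroxy-5,6,7,8,3',5'-hexamethoxyflavone | COc1cc(-c2cc(=O)c3c(OC)c(OC)c(OC)c(OC)c3o2)cc(OC)c1O | intermediate
11 | 5,4'-bis(dichloroboryloxy)-6,7,8,3',5'-pentamethoxyflavone (not isolated) | COc1cc(-c2cc(=O)c3c(OB(Cl)Cl)c(OC)c(OC)c(OC)c3o2)cc(OC)c1OB(Cl)Cl | intermediate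
12 | 5,4'-dihydroxy-6,7,8,3',5'-pentamethoxyflavone | COc1cc(-c2cc(=O)c3c(O)c(OC)c(OC)c(OC)c3o2)cc(OC)c1O | target

**Total step count:** 7. **Longest linear sequence:** 6 (steps 1, 2, 3, 4, 6, 7).

**Three steps most likely to fail**

*Step 6.*
- Risk: the 5-OMe/C4=O pair may hold Li+ or Zn2+ and draw the base to C3–H, and the free ArOH of 8 may protonate 9.
- Fallback: C2 is used with its normal acceptor polarity. It sets out from 6 and comes back at 10.
- Pd(OCOCF3)2/2,2'-bipyridine catalyses the conjugate addition of commercial (4-hydroxy-3,5-dimethoxyphenyl)boronic acid to 6 in THF/AcOH/H2O at 60 °C. This gives racemic 2-(4-hydroxy-3,5-dimethoxyphenyl)-5,6,7,8-tetramethoxychroman-4-one F1.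
- DDQ in dioxane at 100 °C then takes two hydrogens from C2–C3 and delivers 10. The stereocentre of the flavanone is erased, so it needs no control.

*Step 3.*
- Risk: the bromide sits between O– and OMe. It may be reduced back to 2, or the ketone may suffer in hot methoxide.
- Fallback: the C–O bond is made by Dakin oxidation in place of substitution at C–Br. It sets out from 2 and comes back at 4.
- Duff formylation of 2 (hexamethylenetetramine, CF3CO2H, 80 °C, then aq. HCl) gives 3-acetyl-2-hydroxy-4,5,6-trimethoxybenzaldehyde F2.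
- H2O2/NaOH at 0 °C → rt oxidises the aldehyde far faster than the ketone and gives 1-(2,3-dihydroxy-4,5,6-trimethoxyphenyl)ethan-1-one F3.
- MeI (1.0 equiv) and K2CO3 in acetone methylate only the 3-OH, which is not H-bonded to the acetyl group. This gives 4.

*Step 7.*
- Risk: over-cleavage at 6-OMe (next to the new chelate), at the crowded 7-OMe, or at 3'/5'-OMe beside the 4'-O–BCl2 group.
- Fallback: the 5-OH is freed before ring B is present and is carried as a benzyl ether. It sets out from 6 and comes back at 12.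
- BCl3 (1.1 equiv, CH2Cl2, −78 → 0 °C) on 6 gives 5-hydroxy-6,7,8-trimethoxy-4H-chromen-4-one F4.
- BnBr and K2CO3 in DMF at 60 °C give 5-benzyloxy-6,7,8-trimethoxy-4H-chromen-4-one F5.
- TMPZnCl·LiCl gives (5-benzyloxy-6,7,8-trimethoxy-4-oxo-4H-chromen-2-yl)zinc chloride F6.
- Negishi coupling with 8 under the step 6 conditions gives 5-benzyloxy-4'-hydroxy-6,7,8,3',5'-pentamethoxyflavone F7.
- H2 (1 atm) over Pd/C in EtOAc removes the benzyl group and gives 12.

**Further compounds**
F1 | step 6 | 2-(4-hydroxy-3,5-dimethoxyphenyl)-5,6,7,8-tetramethoxychroman-4-one (racemic) | COc1cc(C2CC(=O)c3c(OC)c(OC)c(OC)c(OC)c3O2)cc(OC)c1O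
F2 | step 3 | 3-acetyl-2-hydroxy-4,5,6-trimethoxybenzaldehyde | CC(=O)c1c(O)c(C=O)c(OC)c(OC)c1OC
F3 | step 3 | 1-(2,3-dihydroxy-4,5,6-trimethoxyphenyl)ethan-1-one | CC(=O)c1c(O)c(O)c(OC)c(OC)c1OC
F4 | step 7 | 5-hydroxy-6,7,8-trimethoxy-4H-chromen-4-one | COc1c(OC)c(O)c2c(=O)ccoc2c1OC
F5 | step 7 | 5-benzyloxy-6,7,8-trimethoxy-4H-chromen-4-one | COc1c(OC)c(OCc3ccccc3)c2c(=O)ccoc2c1OC
F6 | step 7 | (5-benzyloxy-6,7,8-trimethoxy-4-oxo-4H-chromen-2-yl)zinc chloride | COc1c(OC)c(OCc3ccccc3)c2c(=O)cc([Zn]Cl)oc2c1OC
F7 | step 7 | 5-benzyloxy-4'-hydroxy-6,7,8,3',5'-pentamethoxyflavone | COc1cc(-c2cc(=O)c3c(OCc4ccccc4)c(OC)c(OC)c(OC)c3o2)cc(OC)c1O
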